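**Retrosynthetic overview**
- Numbering: unit one is rings A, C, B (C2–C8a, C1'–C6'). Unit two is rings D, F, E (C2''–C8a'', C1'''–C6'''). The units are joined C3'–C6''.
- Feature used: O1 of ring C links arene carbon C8a (ring A) to the benzylic stereocentre C2, and O1'' of ring F links C8a'' (ring D) to C2''. Cutting C8a–O1 and C8a''–O1'' turns both stereocentres into plain (S)-benzylic alcohols of the bis(2-haloaryl) bis-carbinol 15.
- Endgame: 21 ⇐ BCl3 unmasking ⇐ bis-flavanone 19 ⇐ benzylic oxidation at C4/C4'' of biflavan 17 ⇐ twofold Pd C–O closure of 15.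
- 15 ⇐ double asymmetric transfer hydrogenation ⇐ diketone 14 ⇐ 1,4-reduction of bis-enone 12 ⇐ two Claisen–Schmidt condensations (with 7 and 11) around a ring-D formylation ⇐ biaryl ketone 6 ⇐ Suzuki–Miyaura coupling of 4 and 5.
- Ring order: rings A, B, D and E are bought. Ring C (bromide) closes first and ring F (chloride) second, in the same flask.

Key step: step 8

Assumption: the C3'–C6'' axis carries three ortho oxygen substituents and one ortho hydrogen. It is treated as freely rotating at room temperature, in line with a target defined without an axial descriptor, so no compound is drawn with axial chirality.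

Step 1
Reactants: 1 5-chloro-1,3-dimethoxybenzene
Product: 4 (4-chloro-2,6-dimethoxyphenyl)boronic acid, via aryllithium 2 (not isolated), via lithium aryltriisopropoxyborate 3 (not isolated)
Conditions: n-BuLi, THF, −78 → 0 °C; B(Oi-Pr)3, −78 °C → rt; 1 M HCl, 0 °C
Reagents that add atoms: triisopropyl borate CC(C)OB(OC(C)C)OC(C)C; water O
Why: Directed ortho-metalation takes the C–H flanked by both methoxy groups (the doubly coordinated and most acidic site), the aryl chloride does not exchange with n-BuLi, and borate trapping followed by brief cold hydrolysis gives the boronic acid.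

Step 2
Reactants: 4 (4-chloro-2,6-dimethoxyphenyl)boronic acid; 5 3'-bromo-4'-methoxyacetophenone
Product: 6 1-(4'-chloro-2',6,6'-trimethoxybiphenyl-3-yl)ethanone
Conditions: Pd(PPh3)4 (5 mol %), K3PO4, DMF, 100 °C (4 in 1.5 equiv)
Reagents that add atoms: none
Why: In this Suzuki–Miyaura coupling, PPh3-ligated zerovalent palladium inserts into the C–Br bond of 5 but not into the electron-rich C–Cl bond of 4 or 6, and nearly anhydrous K3PO4 with an excess of 4 offsets protodeboronation of the 2,6-dimethoxyaryl boronic acid.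

Step 3
Reactants: 6 1-(4'-chloro-2',6,6'-trimethoxybiphenyl-3-yl)ethanone; 7 2-bromo-4,6-dimethoxybenzaldehyde
Product: 8 (E)-3-(2-bromo-4,6-dimethoxyphenyl)-1-(4'-chloro-2',6,6'-trimethoxybiphenyl-3-yl)prop-2-en-1-one
Conditions: KOH, EtOH/THF, rt
Reagents that add atoms: none
Why: In this Claisen–Schmidt condensation 6 is the only enolisable component and 7 the only aldehyde, and E1cB loss of water from the aldol gives the conjugated (E)-enone, which also removes the methyl ketone before the formylation.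

Step 4
Reactants: 8 (E)-3-(2-bromo-4,6-dimethoxyphenyl)-1-(4'-chloro-2',6,6'-trimethoxybiphenyl-3-yl)prop-2-en-1-one
Product: 10 5'-[(E)-3-(2-bromo-4,6-dimethoxyphenyl)acryloyl]-4-chloro-2,2',6-trimethoxybiphenyl-3-carbaldehyde, via ring-D α-chlorobenzyl methyl ether 9 (not isolated)
Conditions: Cl2CHOMe, TiCl4 (excess), CH2Cl2, −78 → 0 °C; then ice/H2O
Reagents that add atoms: dichloromethyl methyl ether COC(Cl)Cl; water O
Why: In this Rieche formylation TiCl4 binds the enone carbonyl and turns rings A and B into electron-poor push–pull arenes, so the chloro(methoxy)carbenium ion attacks ring D, whose two free positions (each ortho to one methoxy, para to the other, next to chlorine) are equivalent by rotation about the biaryl axis and give one aldehyde after hydrolysis.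

Step 5
Reactants: 10 5'-[(E)-3-(2-bromo-4,6-dimethoxyphenyl)acryloyl]-4-chloro-2,2',6-trimethoxybiphenyl-3-carbaldehyde; 11 4'-(benzyloxy)acetophenone
Product: 12 (E,E)-bis-enone (ring B–CO–CH=CH–ring A and ring E–CO–CH=CH–ring D)
Conditions: KOH, EtOH/THF, rt (11 in 1.05 equiv)
Reagents that add atoms: none
Why: In this Claisen–Schmidt condensation 11 is the only enolisable partner because the ketone of 10 is already part of an enone, the aldol dehydrates by E1cB to the (E)-enone, and Michael addition to the first enone is held back by its di-ortho-substituted β-aryl group and the near-stoichiometric amount of 11.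

Step 6
Reactants: 12 (E,E)-bis-enone
Product: 14 saturated diketone (ring B–CO–CH2CH2–ring A and ring E–CO–CH2CH2–ring D), via bis(triethylsilyl enol ether) 13 (not isolated)
Conditions: RhCl(PPh3)3 (5 mol %), Et3SiH, toluene, 70 °C; then cat. HCl, THF/H2O, rt
Reagents that add atoms: none
Why: Rhodium-catalysed 1,4-hydrosilylation of enones with a monohydrosilane places silicon on oxygen and hydride on the β-carbon, the silyl enol ethers shield both carbonyls from over-reduction until mild acid hydrolysis, and the aryl bromide, aryl chloride and benzyl ether survive, as they would not under Pd/C hydrogenation.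

Step 7
Reactants: 14 saturated diketone
Product: 15 (1S)-3-(2-bromo-4,6-dimethoxyphenyl)-1-{3'-[(3S)-3-(4-benzyloxyphenyl)-3-hydroxypropyl]-4'-chloro-2',6,6'-trimethoxybiphenyl-3-yl}propan-1-ol
Conditions: RuCl(p-cymene)[(S,S)-TsDPEN] (4 mol %), HCO2H/Et3N (5:2), CH2Cl2, 35 °C
Reagents that add atoms: none
Why: In this Noyori–Ikariya asymmetric transfer hydrogenation the (S,S)-TsDPEN ruthenium hydride orients each aryl group by a CH/π contact with the cymene ligand and delivers hydride to the Re face of both aryl alkyl ketones, which sets C2 and C2'' as (S) under pure catalyst control (the centres are too remote to influence each other), any wrong-face event ends up in separable (R,S)/(S,R) diastereomers, and the halides and benzyl ether are inert to formate.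

Step 8
Reactants: 15 (S,S)-bis-carbinol
Product: 17 (2S,2''S)-4'''-O-benzyl-5,7,4',5'',7''-penta-O-methyl-3',6''-biflavan, via ring-C-closed chloro carbinol 16 (not isolated)
Conditions: Pd(OAc)2 (10 mol %), RockPhos (2-di-tert-butylphosphino-3-methoxy-6-methyl-2',4',6'-triisopropylbiphenyl, 15 mol %), Cs2CO3 (4 equiv), toluene, 90 °C, argon
Reagents that add atoms: none
Why: Zerovalent palladium formed from Pd(OAc)2 and the phosphine inserts first into the C8a–Br bond of ring A and later into the less reactive C8a''–Cl bond of ring D, and Cs2CO3 then delivers the tethered alkoxide to divalent palladium. The closest known reaction type is the intramolecular Buchwald–Hartwig etherification of 3-(2-haloaryl)propanols bearing secondary carbinols, which gives 2-substituted chromans. Rings C and F each close through a seven-membered oxapalladacycle that contracts to the six-membered pyran by C(sp2)–O reductive elimination. No stereocentre is created: only the O–H bonds at C2 and C2'' are broken, so both (S) centres from step 7 are carried over with retention. The selectivity needed is reductive elimination over β-hydride elimination from the benzylic alkoxide (which would give an aryl ketone and a dehalogenated arene), and it is secured by the very bulky di-tert-butylbiaryl ligand together with the short three-carbon tether. Regiochemistry is fixed by the halogen standing ortho to each tether, and the remaining ethers of the four arenes are inert to the catalyst.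

Step 9
Reactants: 17 (2S,2''S)-biflavan
Product: 18 (2S,2''S)-biflavan-4,4''-diol (mixture of C4 and C4'' epimers)
Conditions: DDQ (2.4 equiv), CH2Cl2/pH 7 phosphate buffer, 0 °C → rt, dilute
Reagents that add atoms: water O
Why: DDQ abstracts hydride from C4–H and C4''–H because the resulting cations are 2,4,6-trioxygenated benzylic cations (the known C4 oxidation of O-alkylated flavans), whereas C2–H and C2''–H would give far less stabilised mono-alkoxybenzyl cations; water traps each cation, the buffer limits acid-induced loss of H3 to a flav-3-ene, and the new C4/C4'' carbinol centres form without control because step 10 erases them.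

Step 10
Reactants: 18 (2S,2''S)-biflavan-4,4''-diol
Product: 19 (2S,2''S)-4'''-O-benzyl-5,7,4',5'',7''-penta-O-methyl-3',6''-biflavanone
Conditions: IBX (3 equiv), DMSO, rt
Reagents that add atoms: none
Why: IBX oxidises secondary benzylic alcohols to ketones under neutral, base-free conditions at room temperature, so the C4/C4'' epimers converge on one bis-ketone, the C2/C2'' centres are not exposed to retro-oxa-Michael opening, and the ethers are inert.

Step 11
Reactants: 19 (2S,2''S)-biflavanone pentamethyl benzyl ether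
Product: 21 (2S,2''S)-7,4',7''-tri-O-methyl-2,3,2'',3''-tetrahydrorobustaflavone (CNP0150873.1), via tris(O-dichloroboryl) intermediate 20 (not isolated)
Conditions: BCl3 (1 M in CH2Cl2, 8 equiv), C6HMe5 (5 equiv), CH2Cl2, −78 → −10 °C; then H2O, 0 °C
Reagents that add atoms: none
Why: BCl3 binds each C4 carbonyl and the peri methoxy oxygen in a six-membered chelate and cleaves only the C5 and C5'' methyl ethers (the known selective 5-O-demethylation of flavanones), while the BCl3/pentamethylbenzene pair removes the aryl benzyl ether at low temperature with the arene trapping the benzyl cation; the unchelated 7-, 4'- and 7''-methyl ethers stay, and the cold, base-free medium avoids ring opening at C2/C2''.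

**Compound list**

1 | 5-chloro-1,3-dimethoxybenzene | COc1cc(Cl)cc(OC)c1 | starting material
2 | (4-chloro-2,6-dimethoxyphenyl)lithium | [Li]c1c(OC)cc(Cl)cc1OC | intermediate
3 | lithium (4-chloro-2,6-dimethoxyphenyl)triisopropoxyborate | [Li+].CC(C)O[B-](OC(C)C)(OC(C)C)c1c(OC)cc(Cl)cc1OC | intermediate
4 | (4-chloro-2,6-dimethoxyphenyl)boronic acid | OB(O)c1c(OC)cc(Cl)cc1OC | intermediate
5 | 3'-bromo-4'-methoxyacetophenone | COc1ccc(C(C)=O)cc1Br | starting material
6 | 1-(4'-chloro-2',6,6'-trimethoxybiphenyl-3-yl)ethanone | CC(=O)c1ccc(OC)c(-c2c(OC)cc(Cl)cc2OC)c1 | intermediate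
7 | 2-bromo-4,6-dimethoxybenzaldehyde | COc1cc(Br)c(C=O)c(OC)c1 | starting material
8 | (E)-3-(2-bromo-4,6-dimethoxyphenyl)-1-(4'-chloro-2',6,6'-trimethoxybiphenyl-3-yl)prop-2-en-1-one | COc1cc(Br)c(/C=C/C(=O)c2ccc(OC)c(-c3c(OC)cc(Cl)cc3OC)c2)c(OC)c1 | intermediate
9 | enone 8 bearing CH(Cl)OMe on the ring-D carbon between Cl and OMe | COc1cc(Br)c(/C=C/C(=O)c2ccc(OC)c(-c3c(OC)cc(Cl)c(C(Cl)OC)c3OC)c2)c(OC)c1 | intermediate
10 | 5'-[(E)-3-(2-bromo-4,6-dimethoxyphenyl)acryloyl]-4-chloro-2,2',6-trimethoxybiphenyl-3-carbaldehyde | COc1cc(Br)c(/C=C/C(=O)c2ccc(OC)c(-c3c(OC)cc(Cl)c(C=O)c3OC)c2)c(OC)c1 | intermediate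
11 | 4'-(benzyloxy)acetophenone | CC(=O)c1ccc(OCc2ccccc2)cc1 | starting material
12 | (E,E)-bis-enone | COc1cc(Br)c(/C=C/C(=O)c2ccc(OC)c(-c3c(OC)cc(Cl)c(/C=C/C(=O)c4ccc(OCc5ccccc5)cc4)c3OC)c2)c(OC)c1 | intermediate
13 | (Z,Z)-bis(triethylsilyl enol ether), geometry of no consequence | COc1cc(Br)c(C/C=C(\O[Si](CC)(CC)CC)c2ccc(OC)c(-c3c(OC)cc(Cl)c(C/C=C(\O[Si](CC)(CC)CC)c4ccc(OCc5ccccc5)cc4)c3OC)c2)c(OC)c1 | intermediate
14 | saturated diketone | COc1cc(Br)c(CCC(=O)c2ccc(OC)c(-c3c(OC)cc(Cl)c(CCC(=O)c4ccc(OCc5ccccc5)cc4)c3OC)c2)c(OC)c1 | intermediate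
15 | (S,S)-bis-carbinol (Br on ring A, Cl on ring D) | COc1cc(Br)c(CC[C@H](O)c2ccc(OC)c(-c3c(OC)cc(Cl)c(CC[C@H](O)c4ccc(OCc5ccccc5)cc4)c3OC)c2)c(OC)c1 | intermediate
16 | (2S)-flavan with ring C closed, ring-D chloride and (S)-carbinol still open | COc1cc(OC)c2c(c1)O[C@H](c1ccc(OC)c(-c3c(OC)cc(Cl)c(CC[C@H](O)c4ccc(OCc5ccccc5)cc4)c3OC)c1)CC2 | intermediate
17 | (2S,2''S)-4'''-O-benzyl-5,7,4',5'',7''-penta-O-methyl-3',6''-biflavan | COc1cc(OC)c2c(c1)O[C@H](c1ccc(OC)c(-c3c(OC)cc4c(c3OC)CC[C@@H](c3ccc(OCc5ccccc5)cc3)O4)c1)CC2 | intermediate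
18 | (2S,2''S)-biflavan-4,4''-diol, C4/C4'' epimers | COc1cc(OC)c2c(c1)O[C@H](c1ccc(OC)c(-c3c(OC)cc4c(c3OC)C(O)C[C@@H](c3ccc(OCc5ccccc5)cc3)O4)c1)CC2O | intermediate
19 | (2S,2''S)-4'''-O-benzyl-5,7,4',5'',7''-penta-O-methyl-3',6''-biflavanone | COc1cc(OC)c2c(c1)O[C@H](c1ccc(OC)c(-c3c(OC)cc4c(c3OC)C(=O)C[C@@H](c3ccc(OCc5ccccc5)cc3)O4)c1)CC2=O | intermediate
20 | 5,5'',4'''-tris(O-dichloroboryl) biflavanone | COc1cc(OB(Cl)Cl)c2c(c1)O[C@H](c1ccc(OC)c(-c3c(OC)cc4c(c3OB(Cl)Cl)C(=O)C[C@@H](c3ccc(OB(Cl)Cl)cc3)O4)c1)CC2=O | intermediate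
21 | (2S,2''S)-7,4',7''-tri-O-methyl-2,3,2'',3''-tetrahydrorobustaflavone | COc1cc(O)c2c(c1)O[C@H](c1ccc(OC)c(-c3c(OC)cc4c(c3O)C(=O)C[C@@H](c3ccc(O)cc3)O4)c1)CC2=O | target

**Step count**

Total step count: 11. Longest linear sequence: 11 steps (1 → 21). Compounds 5, 7 and 11 enter as purchased.

**Steps most likely to fail**

**Step 8.**
- Risk: β-hydride elimination from the benzylic palladium alkoxides would oxidise the carbinol and hydrodehalogenate the arene.
- Risk: oxidative addition into the electron-rich C8a''–Cl bond may be slow, so that ring F does not close.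
- Fallback (from 14, back at 17): the bond made is changed from aryl–O to alkyl–O with inversion. Diketone 14 is reduced with RuCl(p-cymene)[(R,R)-TsDPEN] in HCO2H/Et3N to the (R,R)-bis-carbinol F1. Silylation (TBSCl, imidazole, DMF) gives the bis-TBS ether F2. Palladium-catalysed hydroxylation of both halides (Pd2(dba)3, t-BuBrettPhos, KOH, dioxane/H2O, 100 °C) gives the bis-phenol bis-silyl ether F3. Bu4NF frees the bis-phenol diol F4. A twofold Mitsunobu etherification (PPh3, DIAD, THF, 0 °C) then closes rings C and F with inversion at both carbinols and returns to 17.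

**Step 9.**
- Risk: the C4 cation may lose a C3 proton to give a flav-3-ene, and further hydride loss from C2 would give a flavylium ion and erase the stereocentres.
- Risk: hydride abstraction may compete at C2/C2''.
- Risk: the cation may be captured by an electron-rich arene of a second molecule.
- Fallback (from 12, back at 18): the C4/C4'' oxygens are installed before ring closure and carried through the same palladium closure. Copper-catalysed conjugate borylation (CuCl, NaOt-Bu, DPEphos, B2pin2, MeOH, THF) gives the bis(β-pinacolboryl ketone) F5. NaBO3·4H2O in THF/H2O gives the bis(β-hydroxy ketone) F6. TBSOTf/2,6-lutidine gives the bis(β-silyloxy ketone) F7. Transfer hydrogenation as in step 7 gives the (S,S)-bis-carbinol bis-silyl ether F8. The conditions of step 8 give the (2S,2''S)-bis(4-silyloxyflavan) F9. Bu4NF returns to 18. The C4/C4'' centres are uncontrolled throughout and vanish in step 10.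

**Step 4.**
- Risk: discrimination between ring D and ring A may be poor, since both are halogenated dimethoxyarenes.
- Risk: the Lewis acid may cleave the methyl ether next to the new aldehyde.
- Fallback (from 1, back at 10): the formyl carbon is placed before the biaryl bond and carried as an acetal. Vilsmeier–Haack formylation of 1 (POCl3, DMF) runs through the iminium chloride F10 to 2-chloro-4,6-dimethoxybenzaldehyde F11. Ethylene glycol/TsOH gives the dioxolane F12. n-BuLi metalates the position between the two methoxy groups to the aryllithium F13, which i-PrOBpin traps as the pinacol boronate F14. Suzuki–Miyaura coupling with 5 (Pd(PPh3)4, K3PO4) gives the biaryl keto acetal F15. Claisen–Schmidt condensation with 7 gives the enone acetal F16. Aqueous HCl/THF unmasks 10.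

**Further compounds**

F1 | step 8 | (R,R)-bis-carbinol (enantiomer of 15) | COc1cc(Br)c(CC[C@@H](O)c2ccc(OC)c(-c3c(OC)cc(Cl)c(CC[C@@H](O)c4ccc(OCc5ccccc5)cc4)c3OC)c2)c(OC)c1
F2 | step 8 | (R,R)-bis-TBS ether | COc1cc(Br)c(CC[C@@H](O[Si](C)(C)C(C)(C)C)c2ccc(OC)c(-c3c(OC)cc(Cl)c(CC[C@@H](O[Si](C)(C)C(C)(C)C)c4ccc(OCc5ccccc5)cc4)c3OC)c2)c(OC)c1
F3 | step 8 | (R,R)-bis-phenol bis-silyl ether (OH in place of Br and Cl) | COc1cc(O)c(CC[C@@H](O[Si](C)(C)C(C)(C)C)c2ccc(OC)c(-c3c(OC)cc(O)c(CC[C@@H](O[Si](C)(C)C(C)(C)C)c4ccc(OCc5ccccc5)cc4)c3OC)c2)c(OC)c1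
F4 | step 8 | (R,R)-bis-phenol diol | COc1cc(O)c(CC[C@@H](O)c2ccc(OC)c(-c3c(OC)cc(O)c(CC[C@@H](O)c4ccc(OCc5ccccc5)cc4)c3OC)c2)c(OC)c1
F5 | step 9 | bis(β-pinacolboryl ketone), boron on the carbons that become C4 and C4'' | COc1cc(Br)c(C(CC(=O)c2ccc(OC)c(-c3c(OC)cc(Cl)c(C(CC(=O)c4ccc(OCc5ccccc5)cc4)B4OC(C)(C)C(C)(C)O4)c3OC)c2)B2OC(C)(C)C(C)(C)O2)c(OC)c1
F6 | step 9 | bis(β-hydroxy ketone) | COc1cc(Br)c(C(O)CC(=O)c2ccc(OC)c(-c3c(OC)cc(Cl)c(C(O)CC(=O)c4ccc(OCc5ccccc5)cc4)c3OC)c2)c(OC)c1
F7 | step 9 | bis(β-silyloxy ketone) | COc1cc(Br)c(C(CC(=O)c2ccc(OC)c(-c3c(OC)cc(Cl)c(C(CC(=O)c4ccc(OCc5ccccc5)cc4)O[Si](C)(C)C(C)(C)C)c3OC)c2)O[Si](C)(C)C(C)(C)C)c(OC)c1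
F8 | step 9 | (S,S)-bis-carbinol bis-silyl ether | COc1cc(Br)c(C(C[C@H](O)c2ccc(OC)c(-c3c(OC)cc(Cl)c(C(C[C@H](O)c4ccc(OCc5ccccc5)cc4)O[Si](C)(C)C(C)(C)C)c3OC)c2)O[Si](C)(C)C(C)(C)C)c(OC)c1
F9 | step 9 | (2S,2''S)-bis(4-silyloxyflavan) | COc1cc(OC)c2c(c1)O[C@H](c1ccc(OC)c(-c3c(OC)cc4c(c3OC)C(O[Si](C)(C)C(C)(C)C)C[C@@H](c3ccc(OCc5ccccc5)cc3)O4)c1)CC2O[Si](C)(C)C(C)(C)C
F10 | step 4 | (2-chloro-4,6-dimethoxybenzylidene)dimethyliminium chloride | C[N+](C)=Cc1c(Cl)cc(OC)cc1OC.[Cl-]
F11 | step 4 | 2-chloro-4,6-dimethoxybenzaldehyde | COc1cc(Cl)c(C=O)c(OC)c1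
F12 | step 4 | 2-(2-chloro-4,6-dimethoxyphenyl)-1,3-dioxolane | COc1cc(Cl)c(C2OCCO2)c(OC)c1
F13 | step 4 | [4-chloro-3-(1,3-dioxolan-2-yl)-2,6-dimethoxyphenyl]lithium | COc1cc(Cl)c(C2OCCO2)c(OC)c1[Li]
F14 | step 4 | [4-chloro-3-(1,3-dioxolan-2-yl)-2,6-dimethoxyphenyl]boronic acid pinacol ester | COc1cc(Cl)c(C2OCCO2)c(OC)c1B1OC(C)(C)C(C)(C)O1
F15 | step 4 | 1-[4'-chloro-3'-(1,3-dioxolan-2-yl)-2',6,6'-trimethoxybiphenyl-3-yl]ethanone | CC(=O)c1ccc(OC)c(-c2c(OC)cc(Cl)c(C3OCCO3)c2OC)c1
F16 | step 4 | ethylene acetal of aldehyde 10 | COc1cc(Br)c(/C=C/C(=O)c2ccc(OC)c(-c3c(OC)cc(Cl)c(C4OCCO4)c3OC)c2)c(OC)c1
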